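The synthesis rests on cutting the C1–C6 bond of ring A, the bond that joins the ester-bearing allylic carbinol carbon C1 to the methyl-bearing alkene carbon C6. An intramolecular Nozaki–Hiyama–Kishi coupling makes this bond, closes the cyclohexene ring A onto a finished cycloheptane ring B, creates the C1 stereocentre and fixes the position and cis geometry of the C5=C6 alkene in one operation. Its precursor is a monocyclic ring B that already holds the C3, C4 and C11 stereocentres and carries an acetaldehyde arm on C3, a Z-2-iodopropenyl group on C4 and the C11 hydroxyl as a triethylsilyl ether, which keeps the aldehyde free instead of locked as a lactol.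

Key step: step 12

Remarks on the chemistry (locants, assumption, design corrections)
- Locants used throughout: C1 ester-bearing CH, C2 CH2, C3 and C4 ring-fusion CH (C3 bonded to C11, C4 to C7), C5=C6 alkene with CH3 on C6, C7 CMe2, C8 to C10 CH2, C11 C(CH3)OH; ring A is C1 to C6, ring B is C3, C4, C7 to C11.
- Target check: the compound is 1R,3R,4R,11R; the rings are trans-fused, the C11 oxygen is trans to the C2 arm on C3 and cis to C5 on C4, and the C1 oxygen is cis to C7.
- Assumption: in step 4 the antipode of the ferrocenyl diphosphine is the one that delivers the vinyl group to the enone face giving the R centre at C4; it is fixed by a small test run before scale-up.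
- C11 design: a methyl nucleophile added directly to the C11 ketone is expected to enter anti to the C3 arm and so to give the C11 epimer (oxygen cis to the arm). The route therefore delivers the oxygen, not the methyl carbon, to that face (methylenation, epoxidation, hydride opening).
- Ring enlargement design: the one-carbon enlargement is run on a regiodefined silyl enol ether made from 3-methylcyclohex-2-en-1-one, which places the new CH2 unambiguously between the carbonyl and the carbon next to CMe2.
- Precursor design: both hydroxyls are silylated before the aldehydes are made, so the substrate of the key step is an open aldehyde.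

Step 1
Reactants: 1 3-methylcyclohex-2-en-1-one
Product: 2 3,3-dimethyl-1-(trimethylsilyloxy)cyclohex-1-ene
Conditions: MeMgBr, CuBr·SMe2 (5 mol %), TMSCl, DMPU, THF, −78 °C; Et3N
Reagents that add atoms: methylmagnesium bromide, C[Mg]Br; chlorotrimethylsilane, C[Si](C)(C)Cl
Why: Copper-catalysed, TMSCl-accelerated conjugate addition of the methyl Grignard reagent builds the quaternary CMe2 carbon (the later C7) and traps the enolate regiospecifically as the silyl enol ether whose double bond points toward that carbon; no stereocentre is formed.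

Step 2
Reactants: 2 3,3-dimethyl-1-(trimethylsilyloxy)cyclohex-1-ene
Product: 3 5,5-dimethyl-1-(trimethylsilyloxy)bicyclo[4.1.0]heptane (racemic)
Conditions: Et2Zn, CH2I2, CH2Cl2, 0 °C → rt
Reagents that add atoms: diiodomethane, ICI
Why: Furukawa-type Simmons–Smith cyclopropanation is fastest on electron-rich enol ethers and adds CH2 across the enol ether bond; the racemic cis-fused cyclopropane is only a relay, since both of its stereocentres disappear in step 3.

Step 3
Reactants: 3 5,5-dimethyl-1-(trimethylsilyloxy)bicyclo[4.1.0]heptane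
Product: 5 4,4-dimethylcyclohept-2-en-1-one, via chloro ketone 4 (not isolated)
Conditions: FeCl3, DMF, 0 °C → rt; then NaOAc, MeOH, reflux
Reagents that add atoms: none
Why: Ito–Saegusa ring enlargement: FeCl3 oxidises the siloxycyclopropane to an oxy radical that cleaves the bond shared by both rings, chlorine transfer gives the seven-membered β-chloro ketone 4, and acetate-mediated E1cB loss of HCl gives the enone with CMe2 next to the β-carbon, so the regiochemistry is fixed by the enol ether of step 1.

Step 4
Reactants: 5 4,4-dimethylcyclohept-2-en-1-one; 6 vinylmagnesium bromide; 7 tert-butyl bromoacetate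
Product: 9 tert-butyl 2-[(1R,7R)-7-ethenyl-6,6-dimethyl-2-oxocycloheptyl]acetate, via magnesium enolate 8 (not isolated)
Conditions: 6, CuBr·SMe2 (5 mol %), (R,SP)-1-[2-(diphenylphosphino)ferrocenyl]ethyldicyclohexylphosphine or its antipode (6 mol %), t-BuOMe, −78 °C; then 7, DMPU, −78 → −20 °C
Reagents that add atoms: none
Why: Copper-catalysed enantioselective conjugate addition of a Grignard reagent under a chiral ferrocenyl diphosphine sets C4 by catalyst control (vinyl delivered to the enone face that gives the R centre), and SN2 alkylation of the regiodefined magnesium enolate 8 by the bromoacetate takes place anti to the new vinyl group, which sets C3 trans to C4 (tandem conjugate addition–enolate alkylation).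

Step 5
Reactants: 9 tert-butyl 2-[(1R,7R)-7-ethenyl-6,6-dimethyl-2-oxocycloheptyl]acetate
Product: 10 tert-butyl 2-[(1R,7R)-7-ethenyl-6,6-dimethyl-2-methylidenecycloheptyl]acetate
Conditions: Ph3PCH3Br, KOt-Bu, THF, 0 °C → rt
Reagents that add atoms: methyltriphenylphosphonium bromide, C[P+](c1ccccc1)(c1ccccc1)c1ccccc1.[Br-]
Why: Wittig methylenation converts the ketone into the exocyclic alkene while the tert-butyl ester is inert to the ylide; C3 is the only base-labile centre and already holds the more stable trans arrangement.

Step 6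
Reactants: 10 tert-butyl 2-[(1R,7R)-7-ethenyl-6,6-dimethyl-2-methylidenecycloheptyl]acetate
Product: 11 tert-butyl 2-[(3R,4R,5R)-5-ethenyl-6,6-dimethyl-1-oxaspiro[2.6]nonan-4-yl]acetate
Conditions: mCPBA (1.05 equiv), NaHCO3, CH2Cl2, 0 °C
Reagents that add atoms: 3-chloroperoxybenzoic acid, OOC(=O)c1cccc(Cl)c1
Why: Prilezhaev epoxidation is markedly faster on the 1,1-disubstituted exocyclic alkene than on the monosubstituted vinyl group, and the peracid should approach anti to the neighbouring C3 arm, which allylic 1,3-strain turns out of the alkene plane, so the C11 oxygen is placed trans to that arm and cis to the C4 substituent (substrate control of the new stereocentre C11).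

Step 7
Reactants: 11 tert-butyl 2-[(3R,4R,5R)-5-ethenyl-6,6-dimethyl-1-oxaspiro[2.6]nonan-4-yl]acetate
Product: 12 (1R,2R,3R)-3-ethenyl-2-(2-hydroxyethyl)-1,4,4-trimethylcycloheptan-1-ol
Conditions: LiAlH4, THF, 0 °C → rt
Reagents that add atoms: none
Why: Hydride reduction with LiAlH4 opens the epoxide by SN2 attack at its unhindered CH2 carbon, which turns that carbon into the C11 methyl group and leaves the C11–O bond and configuration untouched, and reduces the ester to the C1 primary alcohol in the same flask.

Step 8
Reactants: 12 (1R,2R,3R)-3-ethenyl-2-(2-hydroxyethyl)-1,4,4-trimethylcycloheptan-1-ol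
Product: 13 (1R,2R,3R)-3-ethenyl-1,4,4-trimethyl-1-(triethylsilyloxy)-2-[2-(triethylsilyloxy)ethyl]cycloheptane
Conditions: TESOTf (2.5 equiv), 2,6-lutidine, CH2Cl2, −78 → 0 °C
Reagents that add atoms: triethylsilyl trifluoromethanesulfonate, CC[Si](CC)(CC)OS(=O)(=O)C(F)(F)F
Why: Silylation with a silyl triflate and a hindered pyridine base caps the primary and the congested tertiary hydroxyl alike, so that neither can add to the aldehydes that follow.

Step 9
Reactants: 13 (1R,2R,3R)-3-ethenyl-1,4,4-trimethyl-1-(triethylsilyloxy)-2-[2-(triethylsilyloxy)ethyl]cycloheptane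
Product: 15 (1R,6R,7R)-2,2,6-trimethyl-6-(triethylsilyloxy)-7-[2-(triethylsilyloxy)ethyl]cycloheptane-1-carbaldehyde, via ozonide 14 (not isolated)
Conditions: O3, CH2Cl2, −78 °C; then PPh3, −78 °C → rt
Reagents that add atoms: ozone, [O-][O+]=O
Why: Ozonolysis (Criegee sequence through ozonide 14) cleaves the only alkene to the C5 aldehyde, and the neutral phosphine reduction avoids epimerisation of the α-centre C4.

Step 10
Reactants: 15 (1R,6R,7R)-2,2,6-trimethyl-6-(triethylsilyloxy)-7-[2-(triethylsilyloxy)ethyl]cycloheptane-1-carbaldehyde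
Product: 16 (1R,2R,3S)-3-[(1Z)-2-iodoprop-1-en-1-yl]-1,4,4-trimethyl-1-(triethylsilyloxy)-2-[2-(triethylsilyloxy)ethyl]cycloheptane
Conditions: EtPPh3I, n-BuLi, THF, rt; I2, −78 °C; NaHMDS, −20 °C; then 15, −78 → −20 °C
Reagents that add atoms: ethyltriphenylphosphonium iodide, CC[P+](c1ccccc1)(c1ccccc1)c1ccccc1.[I-]; iodine, II
Why: Stork–Zhao olefination, a Wittig reaction of the non-stabilised α-iodo ylide under kinetic control, converts the aldehyde into the trisubstituted alkenyl iodide with iodine cis to C4 (Z), the geometry needed for a cis alkene inside ring A.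

Step 11
Reactants: 16 (1R,2R,3S)-3-[(1Z)-2-iodoprop-1-en-1-yl]-1,4,4-trimethyl-1-(triethylsilyloxy)-2-[2-(triethylsilyloxy)ethyl]cycloheptane
Product: 17 2-[(1R,2R,7S)-7-[(1Z)-2-iodoprop-1-en-1-yl]-2,6,6-trimethyl-2-(triethylsilyloxy)cycloheptyl]acetaldehyde
Conditions: (COCl)2, DMSO, CH2Cl2, −78 → −30 °C; Et3N, −78 °C → rt
Reagents that add atoms: none
Why: Swern oxidation applied directly to the silyl ether: the chlorosulfonium reagent cleaves the unhindered primary triethylsilyl ether and oxidises it to the aldehyde in one operation (a known selective oxidative desilylation), while the tertiary silyl ether is too hindered to be cleaved and cannot be oxidised.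

Step 12
Reactants: 17 2-[(1R,2R,7S)-7-[(1Z)-2-iodoprop-1-en-1-yl]-2,6,6-trimethyl-2-(triethylsilyloxy)cycloheptyl]acetaldehyde
Product: 19 (2R,4aR,9R,9aR)-3,5,5,9-tetramethyl-9-(triethylsilyloxy)-2,4a,5,6,7,8,9,9a-octahydro-1H-benzo[7]annulen-2-ol, via alkenylchromium 18 (not isolated)
Conditions: CrCl2 (6 equiv), NiCl2 (2 mol %), degassed DMSO, 0.005 M, rt
Reagents that add atoms: none
Why: Nozaki–Hiyama–Kishi reaction: zerovalent nickel, formed from NiCl2 by divalent chromium, inserts into the carbon–iodine bond of 17, the alkenyl group passes to trivalent chromium with retention of the Z geometry (alkenylchromium 18), and this adds to the C1 aldehyde to give the chromium alkoxide of 19. The closest known reaction type is the intramolecular nickel/chromium-mediated coupling of an alkenyl halide with an aldehyde used to close cyclic allylic alcohols. Ring A closes in a 6-exo-trig mode on the carbonyl, forming C1–C6. The new stereocentre C1 is set by substrate control: ring B holds its bonds at C3 and C4 trans-diequatorial in a half-chair transition state, and the chromium-bound oxygen should avoid eclipsing the C6 methyl group (allylic 1,2-strain) by taking the pseudoaxial position, cis to C7, which is the 1R configuration. The step needs activation of the alkenyl iodide in the presence of an aldehyde, which the nickel/chromium couple secures because it leaves aldehydes and silyl ethers untouched, and cyclisation over oligomerisation, which high dilution and the Z geometry (C6 held next to C1) secure; the C11 silyl ether keeps the aldehyde open.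

Step 13
Reactants: 20 isovanillic acid (3-hydroxy-4-methoxybenzoic acid)
Product: 22 3-(tert-butyldimethylsilyloxy)-4-methoxybenzoic acid, via silyl ester 21 (not isolated)
Conditions: TBSCl (2.2 equiv), imidazole, DMF, rt; then AcOH, H2O, THF, rt
Reagents that add atoms: tert-butyldimethylsilyl chloride, CC(C)(C)[Si](C)(C)Cl
Why: Silylation of both the phenol and the acid followed by hydrolysis of the much more labile silyl ester leaves the aryl silyl ether, which removes the phenol as a competing nucleophile in the esterification.

Step 14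
Reactants: 19 (2R,4aR,9R,9aR)-3,5,5,9-tetramethyl-9-(triethylsilyloxy)-2,4a,5,6,7,8,9,9a-octahydro-1H-benzo[7]annulen-2-ol; 22 3-(tert-butyldimethylsilyloxy)-4-methoxybenzoic acid
Product: 24 (2R,4aR,9R,9aR)-3,5,5,9-tetramethyl-9-(triethylsilyloxy)-2,4a,5,6,7,8,9,9a-octahydro-1H-benzo[7]annulen-2-yl 3-(tert-butyldimethylsilyloxy)-4-methoxybenzoate, via mixed anhydride 23 (not isolated)
Conditions: 22, 2,4,6-Cl3C6H2COCl, Et3N, THF, rt; then 19, DMAP, toluene, rt → 50 °C
Reagents that add atoms: none
Why: Yamaguchi esterification: the acyl-transfer catalyst attacks the less hindered carbonyl of mixed anhydride 23 and the resulting acylpyridinium acylates the secondary allylic C1–OH with retention of configuration, the tertiary C11 oxygen being silylated.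

Step 15
Reactants: 24 (2R,4aR,9R,9aR)-3,5,5,9-tetramethyl-9-(triethylsilyloxy)-2,4a,5,6,7,8,9,9a-octahydro-1H-benzo[7]annulen-2-yl 3-(tert-butyldimethylsilyloxy)-4-methoxybenzoate
Product: 25 (2R,4aR,9R,9aR)-9-hydroxy-3,5,5,9-tetramethyl-2,4a,5,6,7,8,9,9a-octahydro-1H-benzo[7]annulen-2-yl 3-hydroxy-4-methoxybenzoate (target)
Conditions: TBAF (3 equiv), AcOH (3 equiv), THF, 0 °C → rt
Reagents that add atoms: none
Why: Fluoride-induced desilylation removes the aryl and the tertiary silyl ether in one operation, and the acetic acid buffer keeps the benzoate ester, the allylic C1–O bond and the tertiary alcohol intact.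

Compound list
1 | 3-methylcyclohex-2-en-1-one | CC1=CC(=O)CCC1 | starting material
2 | 3,3-dimethyl-1-(trimethylsilyloxy)cyclohex-1-ene | C[Si](C)(C)OC1=CC(C)(C)CCC1 | intermediate
3 | 5,5-dimethyl-1-(trimethylsilyloxy)bicyclo[4.1.0]heptane, racemic cis-fused cyclopropane | C[Si](C)(C)OC12CCCC(C)(C)C1C2 | intermediate
4 | 3-chloro-4,4-dimethylcycloheptan-1-one, racemic | O=C1CC(Cl)C(C)(C)CCC1 | intermediate
5 | 4,4-dimethylcyclohept-2-en-1-one | O=C1C=CC(C)(C)CCC1 | intermediate
6 | vinylmagnesium bromide | C=C[Mg]Br | starting material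
7 | tert-butyl bromoacetate | CC(C)(C)OC(=O)CBr | starting material
8 | bromomagnesium (3R)-3-ethenyl-4,4-dimethylcyclohept-1-en-1-olate | Br[Mg]OC1=C[C@@H](C=C)C(C)(C)CCC1 | intermediate
9 | tert-butyl 2-[(1R,7R)-7-ethenyl-6,6-dimethyl-2-oxocycloheptyl]acetate | CC(C)(C)OC(=O)C[C@@H]1[C@@H](C=C)C(C)(C)CCCC1=O | intermediate
10 | tert-butyl 2-[(1R,7R)-7-ethenyl-6,6-dimethyl-2-methylidenecycloheptyl]acetate | CC(C)(C)OC(=O)C[C@@H]1[C@@H](C=C)C(C)(C)CCCC1=C | intermediate
11 | tert-butyl 2-[(3R,4R,5R)-5-ethenyl-6,6-dimethyl-1-oxaspiro[2.6]nonan-4-yl]acetate | CC(C)(C)OC(=O)C[C@@H]1[C@@H](C=C)C(C)(C)CCC[C@@]1(C2)O2 | intermediate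
12 | (1R,2R,3R)-3-ethenyl-2-(2-hydroxyethyl)-1,4,4-trimethylcycloheptan-1-ol | OCC[C@@H]1[C@@H](C=C)C(C)(C)CCC[C@@]1(C)O | intermediate
13 | (1R,2R,3R)-3-ethenyl-1,4,4-trimethyl-1-(triethylsilyloxy)-2-[2-(triethylsilyloxy)ethyl]cycloheptane | CC[Si](CC)(CC)OCC[C@@H]1[C@@H](C=C)C(C)(C)CCC[C@@]1(C)O[Si](CC)(CC)CC | intermediate
14 | 1,2,4-trioxolane (ozonide) of 13, mixture of epimers at the trioxolane carbon | CC[Si](CC)(CC)OCC[C@@H]1[C@@H](C2OCOO2)C(C)(C)CCC[C@@]1(C)O[Si](CC)(CC)CC | intermediate
15 | (1R,6R,7R)-2,2,6-trimethyl-6-(triethylsilyloxy)-7-[2-(triethylsilyloxy)ethyl]cycloheptane-1-carbaldehyde | CC[Si](CC)(CC)OCC[C@@H]1[C@@H](C=O)C(C)(C)CCC[C@@]1(C)O[Si](CC)(CC)CC | intermediate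
16 | (1R,2R,3S)-3-[(1Z)-2-iodoprop-1-en-1-yl]-1,4,4-trimethyl-1-(triethylsilyloxy)-2-[2-(triethylsilyloxy)ethyl]cycloheptane | CC[Si](CC)(CC)OCC[C@@H]1[C@@H](/C=C(/C)I)C(C)(C)CCC[C@@]1(C)O[Si](CC)(CC)CC | intermediate
17 | 2-[(1R,2R,7S)-7-[(1Z)-2-iodoprop-1-en-1-yl]-2,6,6-trimethyl-2-(triethylsilyloxy)cycloheptyl]acetaldehyde (substrate of the key step) | O=CC[C@@H]1[C@@H](/C=C(/C)I)C(C)(C)CCC[C@@]1(C)O[Si](CC)(CC)CC | intermediate
18 | alkenylchromium dichloride derived from 17, chromium in place of iodine with the same alkene geometry | O=CC[C@@H]1[C@@H](/C=C(/C)[Cr](Cl)Cl)C(C)(C)CCC[C@@]1(C)O[Si](CC)(CC)CC | intermediate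
19 | (2R,4aR,9R,9aR)-3,5,5,9-tetramethyl-9-(triethylsilyloxy)-2,4a,5,6,7,8,9,9a-octahydro-1H-benzo[7]annulen-2-ol (product of the key step; 1R,3R,4R,11R in the route locants) | O[C@@H]1C[C@@H]2[C@@H](C=C1C)C(C)(C)CCC[C@@]2(C)O[Si](CC)(CC)CC | intermediate
20 | isovanillic acid (3-hydroxy-4-methoxybenzoic acid) | COc1ccc(C(=O)O)cc1O | starting material
21 | tert-butyldimethylsilyl 3-(tert-butyldimethylsilyloxy)-4-methoxybenzoate | COc1ccc(C(=O)O[Si](C)(C)C(C)(C)C)cc1O[Si](C)(C)C(C)(C)C | intermediate
22 | 3-(tert-butyldimethylsilyloxy)-4-methoxybenzoic acid | COc1ccc(C(=O)O)cc1O[Si](C)(C)C(C)(C)C | intermediate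
23 | 3-(tert-butyldimethylsilyloxy)-4-methoxybenzoic 2,4,6-trichlorobenzoic anhydride | COc1ccc(C(=O)OC(=O)c2c(Cl)cc(Cl)cc2Cl)cc1O[Si](C)(C)C(C)(C)C | intermediate
24 | (2R,4aR,9R,9aR)-3,5,5,9-tetramethyl-9-(triethylsilyloxy)-2,4a,5,6,7,8,9,9a-octahydro-1H-benzo[7]annulen-2-yl 3-(tert-butyldimethylsilyloxy)-4-methoxybenzoate | COc1ccc(C(=O)O[C@@H]2C[C@@H]3[C@@H](C=C2C)C(C)(C)CCC[C@@]3(C)O[Si](CC)(CC)CC)cc1O[Si](C)(C)C(C)(C)C | intermediate
25 | (2R,4aR,9R,9aR)-9-hydroxy-3,5,5,9-tetramethyl-2,4a,5,6,7,8,9,9a-octahydro-1H-benzo[7]annulen-2-yl 3-hydroxy-4-methoxybenzoate, CNP0210711.2 | COc1ccc(C(=O)O[C@@H]2C[C@@H]3[C@@H](C=C2C)C(C)(C)CCC[C@@]3(C)O)cc1O | target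

Step count and risks

Total: 15 steps. Longest linear sequence: 14 steps (steps 1 to 12, 14 and 15; step 13 is a one-step side branch).

The three operations most likely to fail, most uncertain first:

(a) Conjugate addition and alkylation, step 4. The vinyl transfer may show poor enantiofacial discrimination, the addition at the congested β-carbon next to CMe2 may stall, and proton exchange during the slow alkylation of the magnesium enolate may scramble the enolate position.
Fallback, from 5 back to 9: the two bond formations are separated and the nucleophile class is changed. Dimethyl(vinyl)aluminium (from 6 and Me2AlCl) is added to 5 under catalysis by copper thiophene-2-carboxylate, Cu(O2CC4H3S), and a binaphthol-derived chiral phosphoramidite in Et2O at −30 °C. This is a copper-catalysed conjugate addition of an alkenylalane, a reagent class that tolerates congested β-carbons. The aluminium enolate is silylated with TMSOTf to the isolable silyl enol ether (3R)-3-ethenyl-4,4-dimethyl-1-(trimethylsilyloxy)cyclohept-1-ene F1, on which the enantiomeric purity can be checked before the second centre is set. MeLi in THF at 0 °C then releases the regiodefined lithium (3R)-3-ethenyl-4,4-dimethylcyclohept-1-en-1-olate F2, which is alkylated with 7 in THF/DMPU at −78 °C, anti to the vinyl group, to rejoin the route at 9.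

(b) Epoxidation, step 6. The peracid may attack the face of the exocyclic alkene syn to the C3 arm, or show little facial preference, which would give the C11 epimer after step 7.
Fallback, from 9 back to 11: the order of bond formation at C11 is reversed. Ketone 9 is treated with dimethylsulfonium methylide (trimethylsulfonium iodide, n-BuLi, THF, −10 °C → rt; Corey–Chaykovsky epoxidation). The ylide carbon now enters from the face that proved open, syn to the C3 arm, and the oxygen is left trans to the arm, so epoxide 11 is formed directly from 9 and step 5 is skipped. No compound outside the compound list is formed on this path (F0).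

(c) Ring closure, step 12. The alkenylchromium may add to the other face of the aldehyde, so that the chromium alkoxide ends pseudoequatorial and the C1 epimer predominates.
Fallback, from 17 back to 24: the cyclisation is run as in step 12 and the C1 epimer (2S,4aR,9R,9aR)-3,5,5,9-tetramethyl-9-(triethylsilyloxy)-2,4a,5,6,7,8,9,9a-octahydro-1H-benzo[7]annulen-2-ol F3 is isolated. It is esterified with 22 under Mitsunobu conditions (PPh3, diisopropyl azodicarboxylate, toluene, 0 °C → rt) instead of under the retentive conditions of step 14. SN2 displacement of the activated C1 oxygen by the carboxylate inverts C1 and gives 24 directly, so the route is rejoined at 24 without an extra step.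

Further compounds
F1 | step 4 | (3R)-3-ethenyl-4,4-dimethyl-1-(trimethylsilyloxy)cyclohept-1-ene | C[Si](C)(C)OC1=C[C@@H](C=C)C(C)(C)CCC1
F2 | step 4 | lithium (3R)-3-ethenyl-4,4-dimethylcyclohept-1-en-1-olate | [Li]OC1=C[C@@H](C=C)C(C)(C)CCC1
F0 | step 6 | none | none
F3 | step 12 | (2S,4aR,9R,9aR)-3,5,5,9-tetramethyl-9-(triethylsilyloxy)-2,4a,5,6,7,8,9,9a-octahydro-1H-benzo[7]annulen-2-ol | O[C@H]1C[C@@H]2[C@@H](C=C1C)C(C)(C)CCC[C@@]2(C)O[Si](CC)(CC)CC
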